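**Retrosynthetic overview**

1. The aryl C–O(sulfate) bond is made last, by para-selective C–H sulfatoxylation of the free catechol aldehyde; the sulfate arrives on an oxygen that was never a free OH, so the three oxygens need no differentiation.
2. The formyl group and the free catechol come from OMOM-directed ortho-formylation and acid unmasking of a bis(MOM) aryl decalin.
3. The benzylic C–aryl bond comes from reductive coupling of a decalin aldehyde tosylhydrazone with an arylboronic acid.
4. Ring B and all three stereocentres come from one enantioselective exo Diels–Alder reaction of 1-ethenyl-6,6-dimethylcyclohexene with (Z)-2-methylbut-2-enal.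
5. Ring order: ring A is bought (2,2-dimethylcyclohexanone), ring B is closed by the cycloaddition, and the arene is bought (4-bromocatechol) and attached afterwards.

Assumption: the target is taken as the free aryl hydrogen sulfate exactly as drawn, liberated from its potassium salt in the final work-up; decalin locants in the text follow terpenoid usage (C4 = CMe2, C5=C6 alkene, C8 = CHMe, C9 = quaternary carbon, C10 = ring-fusion CH, C11 = benzylic carbon) and arene locants are primed (C1′ bears C11, C2′ the sulfate, C3′ the CHO, C4′ and C5′ the hydroxyls).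

**Route**

Step 1
Reactants: 1 2,2-dimethylcyclohexan-1-one
Product: 3 6,6-dimethylcyclohex-1-en-1-yl trifluoromethanesulfonate, via lithium 6,6-dimethylcyclohex-1-en-1-olate 2 (not isolated)
Conditions: LiN(iPr)2 (1.1 equiv), THF, −78 °C; then PhNTf2, −78 °C → rt
Reagents that add atoms: N-phenylbis(trifluoromethanesulfonimide), PhNTf2 (O=S(=O)(N(c1ccccc1)S(=O)(=O)C(F)(F)F)C(F)(F)F)
Why: The ketone has only one enolisable position, so deprotonation and O-triflation of the lithium enolate (enol triflate formation) give a single vinyl triflate.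

Step 2
Reactants: 3 6,6-dimethylcyclohex-1-en-1-yl trifluoromethanesulfonate
Product: 4 1-ethenyl-6,6-dimethylcyclohex-1-ene
Conditions: CH2=CHSnBu3 (1.1 equiv), Pd(PPh3)4 (2 mol %), LiCl (3 equiv), THF, 65 °C
Reagents that add atoms: tributyl(vinyl)stannane (C=C[Sn](CCCC)(CCCC)CCCC)
Why: Stille coupling of a vinyl triflate with a vinylstannane gives the 1,3-diene without any cationic intermediate that could move the ring double bond or a methyl group.

Step 3
Reactants: 5 (2Z)-2-bromobut-2-ene
Product: 7 (2Z)-2-methylbut-2-enal, via (2E)-but-2-en-2-yllithium 6 (not isolated)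
Conditions: t-BuLi (2.0 equiv), Et2O, −78 °C; then DMF, −78 → 0 °C; H2O; distil
Reagents that add atoms: N,N-dimethylformamide (CN(C)C=O)
Why: Bromine–lithium exchange at −78 °C retains the alkene geometry and the configurationally stable alkenyllithium is formylated by DMF (Bouveault formylation), so the CHO group ends up cis to the β-methyl group.

Step 4
Reactants: 4 1-ethenyl-6,6-dimethylcyclohex-1-ene; 7 (2Z)-2-methylbut-2-enal
Product: 8 (1R,2R,8aR)-1,2,5,5-tetramethyl-1,2,3,5,6,7,8,8a-octahydronaphthalene-1-carbaldehyde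
Conditions: (R)-1-(2-methylphenyl)-3,3-diphenyltetrahydro-1H,3H-pyrrolo[1,2-c][1,3,2]oxazaborole (20 mol %), HNTf2 (18 mol %), CH2Cl2, −78 → −20 °C
Reagents that add atoms: none
Why: In this chiral-Lewis-acid-catalysed Diels–Alder reaction the enal β-carbon bonds to the unsubstituted vinyl terminus so the quaternary C9 forms at C10, the exo transition state usual for α-methyl enals places CHO cis to H-10, the Z geometry is transferred stereospecifically into the cis CHO/8-methyl relationship, and the (R)-oxazaborolidinium cation leaves the Si face of the enal α-carbon open (formyl C–H···O binding model), which sets the absolute configuration.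

Step 5
Reactants: 9 4-bromobenzene-1,2-diol
Product: 10 4-bromo-1,2-bis(methoxymethoxy)benzene
Conditions: NaH (2.4 equiv), MOMCl (2.4 equiv), DMF, 0 °C → rt
Reagents that add atoms: chloromethyl methyl ether (COCCl)
Why: Williamson etherification of the catechol dianion installs MOM ethers, which survive organolithium and carbonate chemistry, direct ortho-lithiation, and later come off in dilute acid.

Step 6
Reactants: 10 4-bromo-1,2-bis(methoxymethoxy)benzene
Product: 12 [3,4-bis(methoxymethoxy)phenyl]boronic acid, via [3,4-bis(methoxymethoxy)phenyl]lithium 11 (not isolated)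
Conditions: n-BuLi (1.05 equiv), THF, −78 °C; B(OiPr)3, −78 °C → rt; 1 M HCl to pH 5, 0 °C
Reagents that add atoms: triisopropyl borate (CC(C)OB(OC(C)C)OC(C)C); water (O)
Why: Bromine–lithium exchange, borylation and mild hydrolysis is the standard arylboronic acid synthesis, and the pH 5 work-up keeps the MOM ethers.

Step 7
Reactants: 8 (1R,2R,8aR)-1,2,5,5-tetramethyl-1,2,3,5,6,7,8,8a-octahydronaphthalene-1-carbaldehyde; 12 [3,4-bis(methoxymethoxy)phenyl]boronic acid
Product: 15 1,2-bis(methoxymethoxy)-4-{[(1R,2R,8aS)-1,2,5,5-tetramethyl-1,2,3,5,6,7,8,8a-octahydronaphthalen-1-yl]methyl}benzene, via aldehyde tosylhydrazone 13 (not isolated), via diazomethyl decalin 14 (not isolated)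
Conditions: TsNHNH2 (1.05 equiv), 1,4-dioxane, 80 °C; then 12 (2 equiv), K2CO3 (3 equiv), 110 °C
Reagents that add atoms: none
Why: In this Barluenga–Valdés reductive coupling the base converts the tosylhydrazone into the diazoalkane (Bamford–Stevens), the boronic acid traps it, and 1,2-aryl shift followed by protodeboronation gives the CH2–aryl bond without touching the stereocentres; the missing α-hydrogen rules out the usual alkene-forming 1,2-H shift.

Step 8
Reactants: 15 1,2-bis(methoxymethoxy)-4-{[(1R,2R,8aS)-1,2,5,5-tetramethyl-1,2,3,5,6,7,8,8a-octahydronaphthalen-1-yl]methyl}benzene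
Product: 18 2,3-dihydroxy-5-{[(1R,2R,8aS)-1,2,5,5-tetramethyl-1,2,3,5,6,7,8,8a-octahydronaphthalen-1-yl]methyl}benzaldehyde, via aryllithium 16 (not isolated), via bis(methoxymethyl) ether aldehyde 17 (not isolated)
Conditions: n-BuLi (1.5 equiv), TMEDA, THF, −78 → 0 °C; DMF, −78 °C → rt; then 2 M HCl, MeOH, rt
Reagents that add atoms: N,N-dimethylformamide (CN(C)C=O)
Why: OMOM-directed ortho-lithiation takes the ortho position not flanked by the bulky benzylic group (C3′), DMF formylation puts CHO next to O-4′, and the dilute-acid quench cleaves both MOM acetals without protonating the trisubstituted alkene.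

Step 9
Reactants: 18 2,3-dihydroxy-5-{[(1R,2R,8aS)-1,2,5,5-tetramethyl-1,2,3,5,6,7,8,8a-octahydronaphthalen-1-yl]methyl}benzaldehyde
Product: 20 2-formyl-3,4-dihydroxy-6-{[(1R,2R,8aS)-1,2,5,5-tetramethyl-1,2,3,5,6,7,8,8a-octahydronaphthalen-1-yl]methyl}phenyl hydrogen sulfate (CNP0115595.2), via potassium aryl sulfate 19 (not isolated)
Conditions: K2S2O8 (1.2 equiv), K2CO3/KHCO3 buffer (pH 10), H2O–pyridine 1:1, Ar, 0 °C → rt, 36 h; then 1 M HCl to pH 2, 0 °C, C18 desalting
Reagents that add atoms: potassium peroxydisulfate ([K+].[K+].[O-]S(=O)(=O)OOS(=O)(=O)[O-])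
Why: Proposed new method: an Elbs-type para-C–H sulfatoxylation of an unprotected 3-formylcatechol run at the monoanion stage (pH 10) instead of in strong alkali; the monoanion is a hydrogen-bonded pair of phenoxide tautomers of which only the O-5′ phenoxide has a free para carbon (C2′, the para position of O-4′ being blocked by C1′), this carbon attacks a peroxide oxygen of S2O8 2− with loss of sulfate to give a 4-sulfooxycyclohexa-2,5-dienone that re-aromatises by proton loss, while the formyl group and the avoidance of the far more reducing dianion hold back one-electron oxidation to the o-quinone; the closest known reaction type is the Elbs persulfate oxidation of monohydric phenols and hydroxybenzaldehydes, which has not been shown on a free catechol or at a carbon flanked by CHO and a neopentyl-type benzyl group.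

**Compound list**

1 | 2,2-dimethylcyclohexan-1-one | CC1(C)CCCCC1=O | starting material
2 | lithium 6,6-dimethylcyclohex-1-en-1-olate | CC1(C)CCCC=C1[O-].[Li+] | intermediate
3 | 6,6-dimethylcyclohex-1-en-1-yl trifluoromethanesulfonate | CC1(C)CCCC=C1OS(=O)(=O)C(F)(F)F | intermediate
4 | 1-ethenyl-6,6-dimethylcyclohex-1-ene | C=CC1=CCCCC1(C)C | intermediate
5 | (2Z)-2-bromobut-2-ene (Br cis to the C3 methyl) | C/C=C(/C)Br | starting material
6 | (2E)-but-2-en-2-yllithium (Li cis to the C3 methyl, geometry of 5 retained) | C/C=C(/C)[Li] | intermediate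
7 | (2Z)-2-methylbut-2-enal (angelic aldehyde; CHO cis to the C3 methyl) | C/C=C(/C)C=O | intermediate
8 | (1R,2R,8aR)-1,2,5,5-tetramethyl-1,2,3,5,6,7,8,8a-octahydronaphthalene-1-carbaldehyde (CHO, 2-methyl and H-8a on one face, 1-methyl on the other) | C[C@@H]1CC=C2[C@@H](CCCC2(C)C)[C@]1(C)C=O | intermediate
9 | 4-bromobenzene-1,2-diol | Oc1ccc(Br)cc1O | starting material
10 | 4-bromo-1,2-bis(methoxymethoxy)benzene | COCOc1ccc(Br)cc1OCOC | intermediate
11 | [3,4-bis(methoxymethoxy)phenyl]lithium | COCOc1ccc([Li])cc1OCOC | intermediate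
12 | [3,4-bis(methoxymethoxy)phenyl]boronic acid | COCOc1ccc(B(O)O)cc1OCOC | intermediate
13 | 4-methyl-N′-{(E)-[(1R,2R,8aR)-1,2,5,5-tetramethyl-1,2,3,5,6,7,8,8a-octahydronaphthalen-1-yl]methylidene}benzenesulfonohydrazide | C[C@@H]1CC=C2[C@@H](CCCC2(C)C)[C@]1(C)/C=N/NS(=O)(=O)c1ccc(C)cc1 | intermediate
14 | (1R,2R,8aR)-1-(diazomethyl)-1,2,5,5-tetramethyl-1,2,3,5,6,7,8,8a-octahydronaphthalene | C[C@@H]1CC=C2[C@@H](CCCC2(C)C)[C@]1(C)C=[N+]=[N-] | intermediate
15 | 1,2-bis(methoxymethoxy)-4-{[(1R,2R,8aS)-1,2,5,5-tetramethyl-1,2,3,5,6,7,8,8a-octahydronaphthalen-1-yl]methyl}benzene | C[C@@H]1CC=C2[C@@H](CCCC2(C)C)[C@]1(C)Cc1ccc(OCOC)c(OCOC)c1 | intermediate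
16 | (2,3-bis(methoxymethoxy)-5-{[(1R,2R,8aS)-1,2,5,5-tetramethyl-1,2,3,5,6,7,8,8a-octahydronaphthalen-1-yl]methyl}phenyl)lithium | C[C@@H]1CC=C2[C@@H](CCCC2(C)C)[C@]1(C)Cc1cc(OCOC)c(OCOC)c([Li])c1 | intermediate
17 | 2,3-bis(methoxymethoxy)-5-{[(1R,2R,8aS)-1,2,5,5-tetramethyl-1,2,3,5,6,7,8,8a-octahydronaphthalen-1-yl]methyl}benzaldehyde | C[C@@H]1CC=C2[C@@H](CCCC2(C)C)[C@]1(C)Cc1cc(OCOC)c(OCOC)c(C=O)c1 | intermediate
18 | 2,3-dihydroxy-5-{[(1R,2R,8aS)-1,2,5,5-tetramethyl-1,2,3,5,6,7,8,8a-octahydronaphthalen-1-yl]methyl}benzaldehyde | C[C@@H]1CC=C2[C@@H](CCCC2(C)C)[C@]1(C)Cc1cc(O)c(O)c(C=O)c1 | intermediate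
19 | potassium 2-formyl-3,4-dihydroxy-6-{[(1R,2R,8aS)-1,2,5,5-tetramethyl-1,2,3,5,6,7,8,8a-octahydronaphthalen-1-yl]methyl}phenyl sulfate | C[C@@H]1CC=C2[C@@H](CCCC2(C)C)[C@]1(C)Cc1cc(O)c(O)c(C=O)c1OS(=O)(=O)[O-].[K+] | intermediate
20 | 2-formyl-3,4-dihydroxy-6-{[(1R,2R,8aS)-1,2,5,5-tetramethyl-1,2,3,5,6,7,8,8a-octahydronaphthalen-1-yl]methyl}phenyl hydrogen sulfate | C[C@@H]1CC=C2[C@@H](CCCC2(C)C)[C@]1(C)Cc1cc(O)c(O)c(C=O)c1OS(=O)(=O)O | target

**Step count and risk**

Total step count: 9. Longest linear sequence: 6 (steps 1, 2, 4, 7, 8, 9).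

The three steps most likely to fail:

Step 9 (the proposed new step). The risks are oxidation of the catechol to the o-quinone, attack ortho to O-5′, and low conversion; unreacted 18 stays extractable at pH 4 and can be recycled. The fallback uses known chemistry, sets out from 17 (isolated by giving step 8 a neutral aqueous quench instead of the acid) and comes back at 20. The aldehyde of 17 is masked in situ with LiN(Me)CH2CH2NMe2 and the ring is lithiated with n-BuLi (THF, −20 °C) at C2′, the only position ortho to that director (Comins directed ortho-lithiation). Quenching with B(OMe)3 and oxidising with N-methylmorpholine N-oxide gives the phenol 6-hydroxy-2,3-bis(methoxymethoxy)-5-{[(1R,2R,8aS)-1,2,5,5-tetramethyl-1,2,3,5,6,7,8,8a-octahydronaphthalen-1-yl]methyl}benzaldehyde F6. Sulfation of this single free OH with 2,2,2-trichloroethyl chlorosulfate, Et3N and DMAP in CH2Cl2 gives the aryl 2,2,2-trichloroethyl sulfate F7. 2 M HCl in MeOH removes the MOM groups to give the catechol 2,2,2-trichloroethyl sulfate F8, the protected sulfate diester being stable to acid. Zn dust and HCO2NH4 in MeOH at rt release the sulfate monoester, which is acidified cold to 20.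

Step 4. The risks are Z to E isomerisation of 7 under the acid catalyst, slow reaction of the β-substituted enal with the hindered diene, and insufficient enantiomeric excess; the sense of induction is checked on the first run and the (S)-catalyst is used if it is opposite. The fallback sets out from 4 and 7 and comes back at 8. The cycloaddition is run without a chiral catalyst (Me2AlCl, 1.1 equiv, CH2Cl2, −78 → −20 °C), which gives 8 together with its mirror image (1S,2S,8aS)-1,2,5,5-tetramethyl-1,2,3,5,6,7,8,8a-octahydronaphthalene-1-carbaldehyde F1. The racemate is condensed with (1R,2R)-N,N′-dimethyl-1,2-diphenylethane-1,2-diamine (MgSO4, Et2O, rt) to the two diastereomeric aminals, the (4R,5R)-imidazolidine of 8 F2 and the (4R,5R)-imidazolidine of the mirror-image aldehyde F3. These are separated on silica, and F2 is hydrolysed (0.5 M HCl, Et2O, 0 °C) to enantiopure 8.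

Step 7. The risks are competing carbene-type rearrangement of the neopentyl diazoalkane 14 and protodeboronation of the electron-rich boronic acid 12. The fallback sets out from 8 and 10 and comes back at 15. Bromide 10 is exchanged with n-BuLi (THF, −78 °C) to aryllithium 11, which adds to 8 to give the benzylic alcohol [3,4-bis(methoxymethoxy)phenyl][(1R,2R,8aR)-1,2,5,5-tetramethyl-1,2,3,5,6,7,8,8a-octahydronaphthalen-1-yl]methanol F4 as a mixture of carbinol epimers. NaH, CS2 and MeI in THF convert it into the S-methyl xanthate F5, and Bu3SnH with AIBN in toluene at 110 °C (Barton–McCombie deoxygenation) removes the oxygen to give 15.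

Further compounds
F1 | step 4 | (1S,2S,8aS)-1,2,5,5-tetramethyl-1,2,3,5,6,7,8,8a-octahydronaphthalene-1-carbaldehyde | C[C@H]1CC=C2[C@H](CCCC2(C)C)[C@@]1(C)C=O
F2 | step 4 | (4R,5R)-1,3-dimethyl-4,5-diphenyl-2-[(1R,2R,8aR)-1,2,5,5-tetramethyl-1,2,3,5,6,7,8,8a-octahydronaphthalen-1-yl]imidazolidine | C[C@@H]1CC=C2[C@@H](CCCC2(C)C)[C@]1(C)C1N(C)[C@H](c2ccccc2)[C@@H](c2ccccc2)N1C
F3 | step 4 | (4R,5R)-1,3-dimethyl-4,5-diphenyl-2-[(1S,2S,8aS)-1,2,5,5-tetramethyl-1,2,3,5,6,7,8,8a-octahydronaphthalen-1-yl]imidazolidine | C[C@H]1CC=C2[C@H](CCCC2(C)C)[C@@]1(C)C1N(C)[C@H](c2ccccc2)[C@@H](c2ccccc2)N1C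
F4 | step 7 | [3,4-bis(methoxymethoxy)phenyl][(1R,2R,8aR)-1,2,5,5-tetramethyl-1,2,3,5,6,7,8,8a-octahydronaphthalen-1-yl]methanol (both carbinol epimers) | C[C@@H]1CC=C2[C@@H](CCCC2(C)C)[C@]1(C)C(O)c1ccc(OCOC)c(OCOC)c1
F5 | step 7 | O-{[3,4-bis(methoxymethoxy)phenyl][(1R,2R,8aR)-1,2,5,5-tetramethyl-1,2,3,5,6,7,8,8a-octahydronaphthalen-1-yl]methyl} S-methyl carbonodithioate (both epimers) | C[C@@H]1CC=C2[C@@H](CCCC2(C)C)[C@]1(C)C(OC(=S)SC)c1ccc(OCOC)c(OCOC)c1
F6 | step 9 | 6-hydroxy-2,3-bis(methoxymethoxy)-5-{[(1R,2R,8aS)-1,2,5,5-tetramethyl-1,2,3,5,6,7,8,8a-octahydronaphthalen-1-yl]methyl}benzaldehyde | C[C@@H]1CC=C2[C@@H](CCCC2(C)C)[C@]1(C)Cc1cc(OCOC)c(OCOC)c(C=O)c1O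
F7 | step 9 | 2-formyl-3,4-bis(methoxymethoxy)-6-{[(1R,2R,8aS)-1,2,5,5-tetramethyl-1,2,3,5,6,7,8,8a-octahydronaphthalen-1-yl]methyl}phenyl 2,2,2-trichloroethyl sulfate | C[C@@H]1CC=C2[C@@H](CCCC2(C)C)[C@]1(C)Cc1cc(OCOC)c(OCOC)c(C=O)c1OS(=O)(=O)OCC(Cl)(Cl)Cl
F8 | step 9 | 2-formyl-3,4-dihydroxy-6-{[(1R,2R,8aS)-1,2,5,5-tetramethyl-1,2,3,5,6,7,8,8a-octahydronaphthalen-1-yl]methyl}phenyl 2,2,2-trichloroethyl sulfate | C[C@@H]1CC=C2[C@@H](CCCC2(C)C)[C@]1(C)Cc1cc(O)c(O)c(C=O)c1OS(=O)(=O)OCC(Cl)(Cl)Cl
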